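**Plan**
- Retrosynthesis: cut the C5 O–CH3 bond last (free phenol), take the two C=O groups back to a C≡C, then cut the C6–C(sp) bond and the C6–I bond.
- The pyran is then cut at O1–C8a, C4–C4a and O1–C2, giving 3,6-dimethoxybenzyne and 3-methylbut-2-enal; the aryne precursor goes back (O–S, C–Si) to 2,5-dimethoxyphenol.
- Enabling feature: O1 (on C8a) and C4 (on C4a) sit on adjacent ring carbons flanked by the C8 and C5 oxygens, so the pyran can be laid across the triple bond of a symmetric aryne.
- Forward: the benzene ring is bought, the silyl triflate is made in three steps, the pyran (the only ring formed) closes in step 4, then the C6 side chain is attached, oxidised and the 5-OMe is unmasked.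
- Stereochemistry: the target has no stereocentre; the C3=C4 bond is cis by ring constraint.

Key step: step 4

Remark: dielsianone is achiral, so the request for a single enantiomer is met by the constitution alone. 2,5-Dimethoxyphenol, 3-methylbut-2-enal and 4-ethynylanisole are taken as purchasable.

**Route**

Step 1
Reactants: 1 2,5-dimethoxyphenol
Product: 2 2,5-dimethoxyphenyl N-isopropylcarbamate
Conditions: i-PrNCO (1.5 equiv), Et3N (cat.), CH2Cl2, rt
Reagents that add atoms: isopropyl isocyanate, CC(C)N=C=O
Why: Base-catalysed carbamoylation (addition of the phenol O–H across the isocyanate) installs an ortho-directing group that can later be removed under mild E1cB conditions.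

Step 2
Reactants: 2 2,5-dimethoxyphenyl N-isopropylcarbamate
Product: 6 3,6-dimethoxy-2-(trimethylsilyl)phenyl N-isopropylcarbamate, via N-TBS carbamate 3 (not isolated), via aryllithium 4 (not isolated), via N-TBS C-silyl carbamate 5 (not isolated)
Conditions: TBSOTf, TMEDA, Et2O, 0 °C → rt; n-BuLi, TMEDA, −78 °C; TMSCl, −78 °C → rt; aq. NaHSO4
Reagents that add atoms: chlorotrimethylsilane, C[Si](C)(C)Cl
Why: In-situ N-silylation masks the N–H, a Snieckus-type directed ortho-metalation then occurs at the only C–H flanked by two directing oxygens (between the carbamate and the 5-OMe), TMSCl traps the aryllithium at −78 °C before an anionic ortho-Fries shift can start, and the N–Si bond is hydrolysed on acidic work-up.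

Step 3
Reactants: 6 3,6-dimethoxy-2-(trimethylsilyl)phenyl N-isopropylcarbamate
Product: 8 3,6-dimethoxy-2-(trimethylsilyl)phenyl trifluoromethanesulfonate, via silylphenol 7 (not isolated)
Conditions: DBU, Et2NH, MeCN, 40 °C; then PhNTf2, rt
Reagents that add atoms: N-phenylbis(trifluoromethanesulfonimide), O=S(=O)(N(c1ccccc1)S(=O)(=O)C(F)(F)F)C(F)(F)F
Why: DBU-induced E1cB cleavage of the secondary carbamate (the isocyanate is scavenged by Et2NH as a urea) frees the phenoxide, which is O-triflated in the same pot by PhNTf2, and the absence of strong nucleophiles preserves the aryl–Si bond.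

Step 4
Reactants: 8 3,6-dimethoxy-2-(trimethylsilyl)phenyl trifluoromethanesulfonate; 9 3-methylbut-2-enal
Product: 13 5,8-dimethoxy-2,2-dimethyl-2H-chromene, via 3,6-dimethoxybenzyne 10 (not isolated), via benzoxete 11 (not isolated), via o-quinone methide 12 (not isolated)
Conditions: 9 (3 equiv), CsF (3 equiv), MeCN, rt → 50 °C, slow addition of 8
Reagents that add atoms: none
Why: Fluoride attacks silicon and the aryl anion expels triflate (1,2-elimination) to give the C2v-symmetric aryne 10, whose strained bond is made more electrophilic by the two flanking, inductively withdrawing methoxy groups. The carbonyl oxygen of 9 adds to one aryne carbon and the resulting aryl anion closes on the carbonyl carbon (stepwise formal [2+2]) to benzoxete 11, forming O1–C8a and C4–C4a. Thermal 4π-electrocyclic opening of 11 gives the 1-oxatriene 12, and a 6π-oxa-electrocyclisation (six-membered, oxygen onto the dimethyl-substituted terminus) closes the pyran through O1–C2 and restores the benzene ring. The closest known reaction type is the fluoride-triggered reaction of silylaryl triflates with α,β-unsaturated aldehydes to give 2H-chromenes. No stereocentre is created, since C2 carries two methyl groups and the transient stereocentre of 11 is erased on ring opening. Regioselectivity does not arise because both aryne carbons are equivalent, and the required chemoselectivity (carbonyl addition rather than an ene reaction at the allylic methyl C–H or a second aryne capture) is secured by the electrophilic oxygen-flanked aryne, the excess of 9 and the slow aryne release from sparingly soluble CsF.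

Step 5
Reactants: 13 5,8-dimethoxy-2,2-dimethyl-2H-chromene
Product: 14 6-iodo-5,8-dimethoxy-2,2-dimethyl-2H-chromene
Conditions: NIS (1.05 equiv), MeCN, 0 °C → rt, dark
Reagents that add atoms: N-iodosuccinimide, O=C1CCC(=O)N1I
Why: Electrophilic aromatic iodination should occur at C6, which is para to the ring oxygen O1 and ortho to the 5-OMe (C7 is activated by one methoxy group only), and it is irreversible whereas iodonium formation at C3=C4 is reversible in a non-nucleophilic medium.

Step 6
Reactants: 14 6-iodo-5,8-dimethoxy-2,2-dimethyl-2H-chromene; 15 4-ethynylanisole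
Product: 16 5,8-dimethoxy-6-[(4-methoxyphenyl)ethynyl]-2,2-dimethyl-2H-chromene
Conditions: PdCl2(PPh3)2 (cat.), CuI (cat.), Et3N/THF, 50 °C, degassed
Reagents that add atoms: none
Why: Sonogashira coupling of an aryl iodide proceeds under mild conditions even on an electron-rich, ortho-substituted ring and leaves the chromene alkene and the ethers untouched.

Step 7
Reactants: 16 5,8-dimethoxy-6-[(4-methoxyphenyl)ethynyl]-2,2-dimethyl-2H-chromene
Product: 17 1-(5,8-dimethoxy-2,2-dimethyl-2H-chromen-6-yl)-2-(4-methoxyphenyl)ethane-1,2-dione
Conditions: PdCl2 (10 mol%), DMSO, 140 °C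
Reagents that add atoms: dimethyl sulfoxide, CS(C)=O
Why: Pd(II)-catalysed Wacker-type oxidation of a diarylalkyne transfers two oxygen atoms from DMSO to give the benzil, and in the absence of water the chromene alkene, which has no allylic C–H, should not be attacked.

Step 8
Reactants: 17 1-(5,8-dimethoxy-2,2-dimethyl-2H-chromen-6-yl)-2-(4-methoxyphenyl)ethane-1,2-dione
Product: 18 dielsianone, 1-(5-hydroxy-8-methoxy-2,2-dimethyl-2H-chromen-6-yl)-2-(4-methoxyphenyl)ethane-1,2-dione
Conditions: BCl3 (2.2 equiv), CH2Cl2, −78 → −20 °C; H2O
Reagents that add atoms: none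
Why: Chelation-controlled Lewis-acid demethylation: boron bridges the C6 ketone oxygen and the adjacent 5-OMe in a six-membered chelate so that chloride dealkylates only that ether, while the 8-OMe and the anisyl OMe lack a carbonyl partner and the low temperature spares the allylic aryl ether of the pyran.

**Compound list**

1 | 2,5-dimethoxyphenol | COc1ccc(OC)c(O)c1 | starting material
2 | 2,5-dimethoxyphenyl N-isopropylcarbamate | COc1ccc(OC)c(OC(=O)NC(C)C)c1 | intermediate
3 | 2,5-dimethoxyphenyl N-(tert-butyldimethylsilyl)-N-isopropylcarbamate | COc1ccc(OC)c(OC(=O)N(C(C)C)[Si](C)(C)C(C)(C)C)c1 | intermediate (not isolated)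
4 | 6-lithio derivative of 3 (aryllithium between the carbamate and the 5-OMe) | COc1ccc(OC)c(OC(=O)N(C(C)C)[Si](C)(C)C(C)(C)C)c1[Li] | intermediate (not isolated)
5 | 3,6-dimethoxy-2-(trimethylsilyl)phenyl N-(tert-butyldimethylsilyl)-N-isopropylcarbamate | COc1ccc(OC)c(OC(=O)N(C(C)C)[Si](C)(C)C(C)(C)C)c1[Si](C)(C)C | intermediate (not isolated)
6 | 3,6-dimethoxy-2-(trimethylsilyl)phenyl N-isopropylcarbamate | COc1ccc(OC)c(OC(=O)NC(C)C)c1[Si](C)(C)C | intermediate
7 | 3,6-dimethoxy-2-(trimethylsilyl)phenol (formed as its DBU-H phenoxide) | COc1ccc(OC)c(O)c1[Si](C)(C)C | intermediate (not isolated)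
8 | 3,6-dimethoxy-2-(trimethylsilyl)phenyl trifluoromethanesulfonate | COc1ccc(OC)c([Si](C)(C)C)c1OS(=O)(=O)C(F)(F)F | intermediate
9 | 3-methylbut-2-enal | CC(C)=CC=O | starting material
10 | 3,6-dimethoxybenzyne | COC1=CC=C(OC)C#C1 | intermediate (not isolated)
11 | 3,6-dimethoxy-2-(2-methylprop-1-en-1-yl)-2H-benzo[b]oxete (racemic, transient) | COc1ccc(OC)c2c1C(C=C(C)C)O2 | intermediate (not isolated)
12 | (6Z)-2,5-dimethoxy-6-(3-methylbut-2-en-1-ylidene)cyclohexa-2,4-dien-1-one | COC1=CC=C(OC)/C(=C/C=C(C)C)C1=O | intermediate (not isolated)
13 | 5,8-dimethoxy-2,2-dimethyl-2H-chromene | COc1ccc(OC)c2c1C=CC(C)(C)O2 | intermediate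
14 | 6-iodo-5,8-dimethoxy-2,2-dimethyl-2H-chromene | COc1cc(I)c(OC)c2c1OC(C)(C)C=C2 | intermediate
15 | 4-ethynylanisole | COc1ccc(C#C)cc1 | starting material
16 | 5,8-dimethoxy-6-[(4-methoxyphenyl)ethynyl]-2,2-dimethyl-2H-chromene | COc1ccc(C#Cc2cc(OC)c3OC(C)(C)C=Cc3c2OC)cc1 | intermediate
17 | 1-(5,8-dimethoxy-2,2-dimethyl-2H-chromen-6-yl)-2-(4-methoxyphenyl)ethane-1,2-dione | COc1ccc(C(=O)C(=O)c2cc(OC)c3OC(C)(C)C=Cc3c2OC)cc1 | intermediate
18 | dielsianone | COc1ccc(C(=O)C(=O)c2cc(OC)c3c(c2O)C=CC(C)(C)O3)cc1 | target

**Step count**

Total: 8 steps. Longest linear sequence: 8 steps (1 → 18); 9 and 15 enter as purchased materials in steps 4 and 6.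

**Steps most likely to fail**

Step 4. The aryne may be diverted into an ene reaction with the allylic methyl C–H of the enal, or a second aryne may capture the o-quinone methide or the electron-rich product faster than the carbonyl addition/electrocyclisation sequence runs. The fallback sets out from 1 and comes back at 13. O-alkylation of 1 with 3-chloro-3-methylbut-1-yne (K2CO3, KI, cat. CuI, acetone, reflux) should give the aryl propargyl ether 1,4-dimethoxy-2-[(2-methylbut-3-yn-2-yl)oxy]benzene F1. Heating F1 in N,N-diethylaniline at about 190 °C should bring about propargyl Claisen rearrangement into the only free ortho position, a 1,5-hydrogen shift to the same o-quinone methide 12, and oxa-6π closure to 13.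

Step 5. Iodonium addition to the electron-rich C3=C4 styrene bond, or oxidation of the hydroquinone-type ring, may compete with substitution at C6. The fallback sets out from 13 and comes back at 16, using a carbon electrophile instead of a halogen. Vilsmeier–Haack formylation (POCl3, DMF, 0 °C → rt; aqueous NaOAc) should give 5,8-dimethoxy-2,2-dimethyl-2H-chromene-6-carbaldehyde F2 with the same C6 preference. Ohira–Bestmann homologation (dimethyl (1-diazo-2-oxopropyl)phosphonate, K2CO3, MeOH, rt) should convert it into 6-ethynyl-5,8-dimethoxy-2,2-dimethyl-2H-chromene F3. Sonogashira coupling of F3 with 4-iodoanisole (PdCl2(PPh3)2, CuI, Et3N) should then deliver 16.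

Step 7. Under Pd(II) at 140 °C the neighbouring 5-OMe oxygen may attack the activated alkyne in a 5-endo sense (benzofuran formation with loss of the methyl group), or the chromene alkene may be degraded before the double oxygen transfer is complete. The fallback sets out from 14 and comes back at 17 without passing through the alkyne. Pd-catalysed α-arylation of 4'-methoxyacetophenone with 14 (Pd2(dba)3, Xantphos, NaOt-Bu, toluene, 80 °C) should give the deoxybenzoin 2-(5,8-dimethoxy-2,2-dimethyl-2H-chromen-6-yl)-1-(4-methoxyphenyl)ethan-1-one F4. Riley oxidation of its doubly activated methylene (SeO2, dioxane/H2O, reflux) should give 17; the chromene has no allylic C–H to compete.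

**Further compounds**

F1 | step 4 | 1,4-dimethoxy-2-[(2-methylbut-3-yn-2-yl)oxy]benzene | COc1ccc(OC)c(OC(C)(C)C#C)c1
F2 | step 5 | 5,8-dimethoxy-2,2-dimethyl-2H-chromene-6-carbaldehyde | COc1cc(C=O)c(OC)c2c1OC(C)(C)C=C2
F3 | step 5 | 6-ethynyl-5,8-dimethoxy-2,2-dimethyl-2H-chromene | COc1cc(C#C)c(OC)c2c1OC(C)(C)C=C2
F4 | step 7 | 2-(5,8-dimethoxy-2,2-dimethyl-2H-chromen-6-yl)-1-(4-methoxyphenyl)ethan-1-one | COc1ccc(C(=O)Cc2cc(OC)c3OC(C)(C)C=Cc3c2OC)cc1
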